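**Retrosynthetic overview**
1. Ring B is closed last: the C7–C8 bond comes from a Ru-catalysed, hydroxyl-directed intramolecular trans-hydroacylation (formyl C–H activation) of the 5-alkynal 21.
2. 21 comes from the cis-3,4-diol 14 (OsO4 on the Δ3 alkene), with angelate on the secondary O, acetate on the tertiary O, then unmasking of CHO and the carbinol.
3. The C5–C6 bond and the Δ3 alkene come from a Cu-catalysed γ-selective anti-SN2′ allyl–alkynyl coupling of ring-A allylic phosphate 12 with alkyne 11.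
4. Ring A is formed first: asymmetric Robinson annulation of 2-methylpent-4-enal with ethyl vinyl ketone sets C10; allyl becomes CH2CH(OMe)2 (future C9–C8); CBS reduction sets the carbinol that relays chirality to C5.
5. Two side fragments are made separately: alkyne 11 (acetone + ethynylmagnesium bromide) and angelate donor 18 ((Z)-2-bromobut-2-ene + CO2).

Assumption: C-locants in the text follow eudesmane numbering of the target (C3 OAng, C4 OAc/Me, C5 ring-fusion H, C6=C7, C8=O, C10 quaternary Me); the step 1 catalyst enantiomer is taken as the one giving the (R) quaternary centre (otherwise its mirror image is used).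

**Step 1**
Reactants: 1 2-methylpent-4-enal (racemic); 2 pent-1-en-3-one (ethyl vinyl ketone)
Product: 4 (4R)-2,4-dimethyl-4-(prop-2-en-1-yl)cyclohex-2-en-1-one, via keto aldehyde Michael adduct 3 (not isolated)
Conditions: (S)-N-(4-dodecylphenylsulfonyl)pyrrolidine-2-carboxamide (20 mol %), DCE, rt; then KOH, MeOH, 0 °C to rt
Reagents that add atoms: none
Why: Organocatalytic asymmetric Michael addition then aldol condensation (Robinson annulation): the catalyst turns the racemic aldehyde into a configurationally mobile enamine and its sulfonamide N–H guides the vinyl ketone to one face, fixing the quaternary carbon (C10) as R, and only the ethyl-ketone CH2 can condense with the non-enolisable aldehyde to give the six-membered enone.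

**Step 2**
Reactants: 4 (4R)-2,4-dimethyl-4-(prop-2-en-1-yl)cyclohex-2-en-1-one
Product: 6 (4R)-4-(2,2-dimethoxyethyl)-2,4-dimethylcyclohex-2-en-1-one, via ring aldehyde 5 (not isolated)
Conditions: O3, CH2Cl2/MeOH, −78 °C (Sudan III end point); Me2S; then TsOH·H2O (cat.), MeOH, rt
Reagents that add atoms: methanol, CO
Why: Ozonolysis with reductive work-up then acid-catalysed acetalisation: ozone attacks the electron-rich terminal alkene far faster than the conjugated enone, and the aldehyde (not the enone carbonyl) forms the dimethyl acetal in methanol; the quaternary centre is untouched.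

**Step 3**
Reactants: 6 (4R)-4-(2,2-dimethoxyethyl)-2,4-dimethylcyclohex-2-en-1-one
Product: 7 (1R,4R)-4-(2,2-dimethoxyethyl)-2,4-dimethylcyclohex-2-en-1-ol
Conditions: (S)-Me-CBS (20 mol %), BH3·SMe2, THF, −20 °C; MeOH
Reagents that add atoms: none
Why: Corey–Bakshi–Shibata reduction: the (S)-oxazaborolidine treats the substituted alkenyl flank as the large group and delivers hydride 1,2 to give the (1R) allylic alcohol (OH cis to the dimethoxyethyl chain) under catalyst control, the remote quaternary centre having little influence.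

**Step 4**
Reactants: 8 acetone; 9 ethynylmagnesium bromide
Product: 10 2-methylbut-3-yn-2-ol
Conditions: THF, 0 °C to rt; H2O
Reagents that add atoms: none
Why: Grignard 1,2-addition of an acetylide to a ketone; no stereocentre is formed.

**Step 5**
Reactants: 10 2-methylbut-3-yn-2-ol
Product: 11 triethyl[(2-methylbut-3-yn-2-yl)oxy]silane
Conditions: TESOTf, 2,6-lutidine, CH2Cl2, 0 °C
Reagents that add atoms: triethylsilyl trifluoromethanesulfonate, CC[Si](CC)(CC)OS(=O)(=O)C(F)(F)F
Why: Silyl triflate silylation is forceful enough for a tertiary alcohol, and the TES ether later keeps this tertiary oxygen apart from the ring tertiary OH that must be acetylated.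

**Step 6**
Reactants: 7 (1R,4R)-4-(2,2-dimethoxyethyl)-2,4-dimethylcyclohex-2-en-1-ol; 11 triethyl[(2-methylbut-3-yn-2-yl)oxy]silane
Product: 13 triethyl({4-[(1R,6R)-6-(2,2-dimethoxyethyl)-2,6-dimethylcyclohex-2-en-1-yl]-2-methylbut-3-yn-2-yl}oxy)silane, via allylic phosphate 12 (not isolated)
Conditions: n-BuLi, THF, −78 °C; ClP(O)(OEt)2, −78 to 0 °C; then 11, CuCl (10 mol %), LiOt-Bu, THF, 40 °C
Reagents that add atoms: none
Why: Copper-catalysed γ-selective allyl–alkynyl coupling (anti-SN2′ allylic substitution) of the in situ phosphate: the copper acetylide attacks alkene terminus C5 on the face opposite the phosphate and reductive elimination forms the C5–C(sp) bond, so the (1R) carbinol is relayed into the new (R) centre at C5 (alkynyl trans to the dimethoxyethyl chain) while the double bond moves to C3=C4.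

**Step 7**
Reactants: 13 triethyl({4-[(1R,6R)-6-(2,2-dimethoxyethyl)-2,6-dimethylcyclohex-2-en-1-yl]-2-methylbut-3-yn-2-yl}oxy)silane
Product: 14 (1S,2R,5R,6S)-5-(2,2-dimethoxyethyl)-1,5-dimethyl-6-{3-methyl-3-[(triethylsilyl)oxy]but-1-yn-1-yl}cyclohexane-1,2-diol
Conditions: OsO4 (5 mol %), NMO, MeSO2NH2, acetone/H2O, rt
Reagents that add atoms: N-methylmorpholine N-oxide, C[N+]1([O-])CCOCC1; water, O
Why: Upjohn syn-dihydroxylation: OsO4 adds to the only alkene from the face opposite the allylic alkynyl group (and the quasi-axial C10 methyl), setting both carbinol centres cis to each other and trans to the alkyne with the C4 methyl on the alkyne face; alkyne, acetal and silyl ether are inert.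

**Step 8**
Reactants: 15 (2Z)-2-bromobut-2-ene
Product: 17 (2Z)-2-methylbut-2-enoic acid (angelic acid), via vinyllithium 16 (not isolated)
Conditions: t-BuLi (2 equiv), Et2O, −78 °C; CO2; 1 M HCl
Reagents that add atoms: carbon dioxide, O=C=O
Why: Bromine–lithium exchange and carboxylation of the vinyllithium both proceed with retention of double-bond geometry at −78 °C, giving the Z acid free of tiglic acid.

**Step 9**
Reactants: 17 (2Z)-2-methylbut-2-enoic acid
Product: 18 (2Z)-2-methylbut-2-enoic 2,4,6-trichlorobenzoic anhydride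
Conditions: 2,4,6-trichlorobenzoyl chloride, Et3N, toluene, 0 °C to rt; filtered, used directly
Reagents that add atoms: 2,4,6-trichlorobenzoyl chloride, O=C(Cl)c1c(Cl)cc(Cl)cc1Cl
Why: Yamaguchi mixed-anhydride formation activates the acid under mild base without the Z-to-E isomerisation that accompanies acid chloride formation.

**Step 10**
Reactants: 14 (1S,2R,5R,6S)-5-(2,2-dimethoxyethyl)-1,5-dimethyl-6-{3-methyl-3-[(triethylsilyl)oxy]but-1-yn-1-yl}cyclohexane-1,2-diol; 18 (2Z)-2-methylbut-2-enoic 2,4,6-trichlorobenzoic anhydride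
Product: 19 (1R,2S,3S,4R)-4-(2,2-dimethoxyethyl)-2-hydroxy-2,4-dimethyl-3-{3-methyl-3-[(triethylsilyl)oxy]but-1-yn-1-yl}cyclohexyl (2Z)-2-methylbut-2-enoate
Conditions: toluene, 80 °C (no DMAP)
Reagents that add atoms: none
Why: Yamaguchi esterification without nucleophilic catalyst: the secondary alcohol attacks the unhindered angeloyl carbonyl of the mixed anhydride while the tertiary OH and the TES ether stay untouched, and leaving out DMAP keeps the Z geometry; no stereocentre changes.

**Step 11**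
Reactants: 19 (1R,2S,3S,4R)-4-(2,2-dimethoxyethyl)-2-hydroxy-2,4-dimethyl-3-{3-methyl-3-[(triethylsilyl)oxy]but-1-yn-1-yl}cyclohexyl (2Z)-2-methylbut-2-enoate
Product: 21 (1R,2S,3S,4R)-2-(acetyloxy)-3-(3-hydroxy-3-methylbut-1-yn-1-yl)-2,4-dimethyl-4-(2-oxoethyl)cyclohexyl (2Z)-2-methylbut-2-enoate, via silyl acetal acetate 20 (not isolated)
Conditions: Ac2O, DMAP, Et3N, CH2Cl2, 40 °C; MeOH; then 1 M aq HCl, THF, rt
Reagents that add atoms: acetic anhydride, CC(=O)OC(C)=O; water, O
Why: DMAP-catalysed (Steglich-type) acetylation of the only free, tertiary hydroxyl followed by acid hydrolysis, which cleaves the dimethyl acetal and the tertiary TES ether but leaves the tertiary acetate and the angelate intact; no stereocentre is affected.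

**Step 12**
Reactants: 21 (1R,2S,3S,4R)-2-(acetyloxy)-3-(3-hydroxy-3-methylbut-1-yn-1-yl)-2,4-dimethyl-4-(2-oxoethyl)cyclohexyl (2Z)-2-methylbut-2-enoate
Product: 22 (1S,2R,4aR,8aR)-1-(acetyloxy)-7-(2-hydroxypropan-2-yl)-1,4a-dimethyl-6-oxo-1,2,3,4,4a,5,6,8a-octahydronaphthalen-2-yl (2Z)-2-methylbut-2-enoate (CNP0351454.1)
Conditions: [Cp*RuCl]4 (5 mol %), CH2Cl2 (0.02 M), rt to 40 °C
Reagents that add atoms: none
Why: Proposed new method: hydroxyl-directed Ru-catalysed intramolecular trans-hydroacylation, in which the propargylic OH hydrogen-bonds to the chloride of alkyne-bound Cp*RuCl, the tethered formyl C–H adds to Ru (σ-complex/oxidative addition), hydride goes inner-sphere to the distal alkyne carbon C6 to give a ruthenacyclopropene, and the acyl group migrates to the OH-proximal carbene carbon C7 anti to that hydrogen, the only geometry that places C5 and C8 cis and so closes the six-membered enone without touching a stereocentre; the closest known reactions are Ru-catalysed hydroxyl-directed trans-hydrostannation/-silylation/-hydrogenation of propargylic alcohols and Rh-catalysed trans-hydroacylation of 4-alkynals to cyclopentenones.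

**Compound list**
1 | 2-methylpent-4-enal (racemic) | C=CCC(C)C=O | starting material
2 | pent-1-en-3-one (ethyl vinyl ketone) | CCC(=O)C=C | starting material
3 | (2R)-2-methyl-5-oxo-2-(prop-2-en-1-yl)heptanal | CCC(=O)CC[C@](C)(CC=C)C=O | intermediate
4 | (4R)-2,4-dimethyl-4-(prop-2-en-1-yl)cyclohex-2-en-1-one | O=C1CC[C@](C)(CC=C)C=C1C | intermediate
5 | 2-[(1R)-1,3-dimethyl-4-oxocyclohex-2-en-1-yl]acetaldehyde | O=C1CC[C@](C)(CC=O)C=C1C | intermediate
6 | (4R)-4-(2,2-dimethoxyethyl)-2,4-dimethylcyclohex-2-en-1-one | O=C1CC[C@](C)(CC(OC)OC)C=C1C | intermediate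
7 | (1R,4R)-4-(2,2-dimethoxyethyl)-2,4-dimethylcyclohex-2-en-1-ol | O[C@@H]1CC[C@](C)(CC(OC)OC)C=C1C | intermediate
8 | acetone | CC(C)=O | starting material
9 | ethynylmagnesium bromide | C#C[Mg]Br | starting material
10 | 2-methylbut-3-yn-2-ol | C#CC(C)(C)O | intermediate
11 | triethyl[(2-methylbut-3-yn-2-yl)oxy]silane | C#CC(C)(C)O[Si](CC)(CC)CC | intermediate
12 | diethyl (1R,4R)-4-(2,2-dimethoxyethyl)-2,4-dimethylcyclohex-2-en-1-yl phosphate | CCOP(=O)(OCC)O[C@@H]1CC[C@](C)(CC(OC)OC)C=C1C | intermediate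
13 | triethyl({4-[(1R,6R)-6-(2,2-dimethoxyethyl)-2,6-dimethylcyclohex-2-en-1-yl]-2-methylbut-3-yn-2-yl}oxy)silane | C1=C(C)[C@H](C#CC(C)(C)O[Si](CC)(CC)CC)[C@@](C)(CC(OC)OC)CC1 | intermediate
14 | (1S,2R,5R,6S)-5-(2,2-dimethoxyethyl)-1,5-dimethyl-6-{3-methyl-3-[(triethylsilyl)oxy]but-1-yn-1-yl}cyclohexane-1,2-diol | O[C@@H]1CC[C@](C)(CC(OC)OC)[C@@H](C#CC(C)(C)O[Si](CC)(CC)CC)[C@]1(C)O | intermediate
15 | (2Z)-2-bromobut-2-ene | C/C=C(/C)Br | starting material
16 | (2E)-but-2-en-2-yllithium | C/C=C(/C)[Li] | intermediate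
17 | (2Z)-2-methylbut-2-enoic acid (angelic acid) | C/C=C(/C)C(=O)O | intermediate
18 | (2Z)-2-methylbut-2-enoic 2,4,6-trichlorobenzoic anhydride | C/C=C(/C)C(=O)OC(=O)c1c(Cl)cc(Cl)cc1Cl | intermediate
19 | (1R,2S,3S,4R)-4-(2,2-dimethoxyethyl)-2-hydroxy-2,4-dimethyl-3-{3-methyl-3-[(triethylsilyl)oxy]but-1-yn-1-yl}cyclohexyl (2Z)-2-methylbut-2-enoate | C/C=C(/C)C(=O)O[C@@H]1CC[C@](C)(CC(OC)OC)[C@@H](C#CC(C)(C)O[Si](CC)(CC)CC)[C@]1(C)O | intermediate
20 | (1R,2S,3S,4R)-2-(acetyloxy)-4-(2,2-dimethoxyethyl)-2,4-dimethyl-3-{3-methyl-3-[(triethylsilyl)oxy]but-1-yn-1-yl}cyclohexyl (2Z)-2-methylbut-2-enoate | C/C=C(/C)C(=O)O[C@@H]1CC[C@](C)(CC(OC)OC)[C@@H](C#CC(C)(C)O[Si](CC)(CC)CC)[C@]1(C)OC(C)=O | intermediate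
21 | (1R,2S,3S,4R)-2-(acetyloxy)-3-(3-hydroxy-3-methylbut-1-yn-1-yl)-2,4-dimethyl-4-(2-oxoethyl)cyclohexyl (2Z)-2-methylbut-2-enoate | C/C=C(/C)C(=O)O[C@@H]1CC[C@](C)(CC=O)[C@@H](C#CC(C)(C)O)[C@]1(C)OC(C)=O | intermediate
22 | (1S,2R,4aR,8aR)-1-(acetyloxy)-7-(2-hydroxypropan-2-yl)-1,4a-dimethyl-6-oxo-1,2,3,4,4a,5,6,8a-octahydronaphthalen-2-yl (2Z)-2-methylbut-2-enoate | C/C=C(/C)C(=O)O[C@@H]1CC[C@]2(C)CC(=O)C(C(C)(C)O)=C[C@H]2[C@]1(C)OC(C)=O | target

**Step count and risks**
Total step count: 12. Longest linear sequence: 8 (steps 1, 2, 3, 6, 7, 10, 11, 12); the alkyne branch (steps 4, 5) joins at step 6 and the angelate branch (steps 8, 9) at step 10.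

Step 12 (the proposed new reaction). Risks are decarbonylation with CO poisoning of Ru, 5-exo delivery of the acyl group, and the need for ring A to adopt the chair with syn-axial C4/C10 methyls before closure. The fallback uses only known chemistry, sets out from 21 and returns to 22. Established hydroxyl-directed trans-hydrostannation ([Cp*RuCl]4 cat., Bu3SnH, CH2Cl2) puts tin on the OH-proximal carbon and gives (1R,2S,3R,4R)-2-(acetyloxy)-3-[(1Z)-3-hydroxy-3-methyl-2-(tributylstannyl)but-1-en-1-yl]-2,4-dimethyl-4-(2-oxoethyl)cyclohexyl (2Z)-2-methylbut-2-enoate F1. Iododestannylation (I2, CH2Cl2, 0 °C) with retention gives the corresponding (1Z)-3-hydroxy-2-iodo-3-methylbut-1-en-1-yl compound F2. An intramolecular Nozaki–Hiyama–Kishi reaction (CrCl2, NiCl2 cat., DMF) closes ring B to (1S,2R,4aR,8aR)-1-(acetyloxy)-6-hydroxy-7-(2-hydroxypropan-2-yl)-1,4a-dimethyl-1,2,3,4,4a,5,6,8a-octahydronaphthalen-2-yl (2Z)-2-methylbut-2-enoate F3 (C6 epimers). Dess–Martin oxidation of the secondary allylic alcohol then gives 22.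

Step 6. The γ-carbon is flanked by a quaternary centre and the alkene carries a β-methyl, so coupling may be slow or give α-substitution or diene. The fallback replaces the coupling by a sigmatropic transfer; it sets out from 6 and returns at 13. (R)-Me-CBS/BH3 gives the epimeric (1S,4R)-4-(2,2-dimethoxyethyl)-2,4-dimethylcyclohex-2-en-1-ol F4. KH and Bu3SnCH2I give tributyl({[(1S,4R)-4-(2,2-dimethoxyethyl)-2,4-dimethylcyclohex-2-en-1-yl]oxy}methyl)stannane F5. n-BuLi at −78 °C triggers the suprafacial [2,3]-Wittig–Still rearrangement to [(1R,6R)-6-(2,2-dimethoxyethyl)-2,6-dimethylcyclohex-2-en-1-yl]methanol F6. Buffered Dess–Martin oxidation gives (1R,6R)-6-(2,2-dimethoxyethyl)-2,6-dimethylcyclohex-2-ene-1-carbaldehyde F7, and CBr4/PPh3 gives (5R,6R)-6-(2,2-dibromoethenyl)-5-(2,2-dimethoxyethyl)-1,5-dimethylcyclohex-1-ene F8. n-BuLi (2 equiv), then acetone, then TESOTf (Corey–Fuchs alkynylation with in situ trapping) gives 13.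

Step 1. Enamine catalysis must distinguish methyl from allyl at the α-carbon, so the ee may be only moderate. The fallback gives up asymmetric catalysis at this stage; it sets out from 1 and 2 and returns at 7. Pyrrolidine-catalysed Robinson annulation gives racemic 2,4-dimethyl-4-(prop-2-en-1-yl)cyclohex-2-en-1-one F9. The step 2 conditions give racemic 4-(2,2-dimethoxyethyl)-2,4-dimethylcyclohex-2-en-1-one F10. (S)-Me-CBS reduction of the racemate is catalyst-controlled at the carbinol and gives 7 together with (1R,4S)-4-(2,2-dimethoxyethyl)-2,4-dimethylcyclohex-2-en-1-ol F11, which is removed by chromatography (maximum 50 % yield).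

**Further compounds**
F1 | step 12 | (1R,2S,3R,4R)-2-(acetyloxy)-3-[(1Z)-3-hydroxy-3-methyl-2-(tributylstannyl)but-1-en-1-yl]-2,4-dimethyl-4-(2-oxoethyl)cyclohexyl (2Z)-2-methylbut-2-enoate | C/C=C(/C)C(=O)O[C@@H]1CC[C@](C)(CC=O)[C@@H](/C=C(\[Sn](CCCC)(CCCC)CCCC)C(C)(C)O)[C@]1(C)OC(C)=O
F2 | step 12 | (1R,2S,3R,4R)-2-(acetyloxy)-3-[(1Z)-3-hydroxy-2-iodo-3-methylbut-1-en-1-yl]-2,4-dimethyl-4-(2-oxoethyl)cyclohexyl (2Z)-2-methylbut-2-enoate | C/C=C(/C)C(=O)O[C@@H]1CC[C@](C)(CC=O)[C@@H](/C=C(\I)C(C)(C)O)[C@]1(C)OC(C)=O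
F3 | step 12 | (1S,2R,4aR,8aR)-1-(acetyloxy)-6-hydroxy-7-(2-hydroxypropan-2-yl)-1,4a-dimethyl-1,2,3,4,4a,5,6,8a-octahydronaphthalen-2-yl (2Z)-2-methylbut-2-enoate | C/C=C(/C)C(=O)O[C@@H]1CC[C@]2(C)CC(O)C(C(C)(C)O)=C[C@H]2[C@]1(C)OC(C)=O
F4 | step 6 | (1S,4R)-4-(2,2-dimethoxyethyl)-2,4-dimethylcyclohex-2-en-1-ol | O[C@H]1CC[C@](C)(CC(OC)OC)C=C1C
F5 | step 6 | tributyl({[(1S,4R)-4-(2,2-dimethoxyethyl)-2,4-dimethylcyclohex-2-en-1-yl]oxy}methyl)stannane | CCCC[Sn](CCCC)(CCCC)CO[C@H]1CC[C@](C)(CC(OC)OC)C=C1C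
F6 | step 6 | [(1R,6R)-6-(2,2-dimethoxyethyl)-2,6-dimethylcyclohex-2-en-1-yl]methanol | C1=C(C)[C@H](CO)[C@@](C)(CC(OC)OC)CC1
F7 | step 6 | (1R,6R)-6-(2,2-dimethoxyethyl)-2,6-dimethylcyclohex-2-ene-1-carbaldehyde | C1=C(C)[C@H](C=O)[C@@](C)(CC(OC)OC)CC1
F8 | step 6 | (5R,6R)-6-(2,2-dibromoethenyl)-5-(2,2-dimethoxyethyl)-1,5-dimethylcyclohex-1-ene | C1=C(C)[C@H](C=C(Br)Br)[C@@](C)(CC(OC)OC)CC1
F9 | step 1 | 2,4-dimethyl-4-(prop-2-en-1-yl)cyclohex-2-en-1-one (racemic) | O=C1CCC(C)(CC=C)C=C1C
F10 | step 1 | 4-(2,2-dimethoxyethyl)-2,4-dimethylcyclohex-2-en-1-one (racemic) | O=C1CCC(C)(CC(OC)OC)C=C1C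
F11 | step 1 | (1R,4S)-4-(2,2-dimethoxyethyl)-2,4-dimethylcyclohex-2-en-1-ol | O[C@@H]1CC[C@@](C)(CC(OC)OC)C=C1C
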